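The two benzylic bonds flanking the C3–C4 bond of the oxolane are cut: aryl–C7′ and C3–C7 (C7 and C7′ are the benzylic CH2 groups on C3 and C4). The feature exploited is the unit aryl–C7′H2–C4H(C5H2–O)–C3, which lies hidden in the cyclopropane C6H2–C5H–C1 of a 3-oxabicyclo[3.1.0]hexan-2-one whose C1 bears an ester. In one flask an arylcopper reagent opens this strained ring at C6 and the released malonate-type enolate is benzylated at C3, so the full carbon skeleton arises with C4 already (R). The precursor is the ethyl ester of that bicyclic lactone, available in one step from diethyl malonate and (R)-epichlorohydrin; decarboxylation, reduction and ring closure finish the route.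

Key step: step 3

Assumption: the benzylic bromide used in the key step is taken as a purchased reagent; bromides of this electron-rich type age on storage, so it should be filtered through a short silica plug just before use.

Step 1
Reactants: 1 diethyl malonate; 2 (R)-epichlorohydrin
Product: 6 ethyl (1S,5R)-2-oxo-3-oxabicyclo[3.1.0]hexane-1-carboxylate, via chlorohydrin malonate 3 (not isolated), via oxiranylmethyl malonate 4 (not isolated), via cyclopropylmethanolate 5 (not isolated)
Conditions: NaOEt (1.05 equiv), 1 (1.2 equiv), EtOH, rt then reflux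
Reagents that add atoms: none
Why: Tandem alkylation–cyclopropanation–lactonisation of a malonate: the malonate anion opens the oxirane of 2 at its CH2 to give 3, the alkoxide closes the transposed oxirane 4 with loss of chloride, a 3-exo-tet SN2 attack of the malonate carbanion on the oxirane CH with inversion turns the single stereocentre of 2 into C5 (R) of 5, and the CH2O− of 5 can only lactonise onto the cis ester, which fixes C1 as (S).

Step 2
Reactants: 7 4-bromo-1,2-dimethoxybenzene
Product: 8 (3,4-dimethoxyphenyl)magnesium bromide
Conditions: Mg turnings, I2 (cat.), THF, 40–50 °C; solution titrated before use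
Reagents that add atoms: magnesium, [Mg]
Why: Grignard reagent formation by insertion of magnesium into the aryl C–Br bond, routine for an electron-rich aryl bromide in THF.

Step 3
Reactants: 6 ethyl (1S,5R)-2-oxo-3-oxabicyclo[3.1.0]hexane-1-carboxylate; 8 (3,4-dimethoxyphenyl)magnesium bromide; 9 3,4-dimethoxybenzyl bromide
Product: 11 ethyl (3R,4R)-3,4-bis(3,4-dimethoxybenzyl)-2-oxotetrahydrofuran-3-carboxylate, via bromomagnesium lactone enolate 10 (not isolated)
Conditions: 8 (1.2 equiv), CuI (10 mol%), THF, −30 to 0 °C; then 9 (1.5 equiv), DMPU, 0 to 40 °C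
Reagents that add atoms: none
Why: Transmetalation of 8 to copper should give an arylcopper species that attacks the cyclopropane CH2 (C6) of 6 in an SN2-like homoconjugate addition, the C1–C6 bond breaking with relief of ring strain to leave the chelated enolate 10, which is C-benzylated by 9 once DMPU loosens the magnesium chelate. The closest known reaction type is the copper-catalysed Grignard opening of cyclopropane-1,1-dicarbonyl compounds at the unsubstituted ring carbon, joined here to the ordinary alkylation of a malonate-type enolate. No ring is closed: the three-membered ring is opened and the lactone ring is left intact. The new quaternary centre C3 is set by substrate control, the benzyl group entering the enolate face anti to the C4 arylmethyl group, while C4 is a spectator that keeps the configuration of C5 of 6. The step needs attack at C6 and not at the ring-fusion CH or a carbonyl group, which the lower substitution of C6, the better overlap of the exocyclic C1–C6 bond with both acyl groups and the soft copper nucleophile at low temperature should secure. The facial selectivity of the benzylation is not critical, because C3 loses its ester and is re-set in step 4.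

Step 4
Reactants: 11 ethyl (3R,4R)-3,4-bis(3,4-dimethoxybenzyl)-2-oxotetrahydrofuran-3-carboxylate
Product: 14 (3R,4R)-3,4-bis(3,4-dimethoxybenzyl)dihydrofuran-2(3H)-one, via lithium lactone enolate 12 (not isolated), via cis-lactone 13 (not isolated)
Conditions: LiCl (3 equiv), H2O (2 equiv), DMSO, 150 °C; then DBU (0.2 equiv), toluene, 60 °C on the crude
Reagents that add atoms: none
Why: Krapcho dealkoxycarbonylation, in which chloride dealkylates the ethyl ester and the carboxylate loses CO2 to give 12, followed by protonation and DBU-mediated epimerisation of any cis isomer 13 through the same enolate, should settle C3 in the thermodynamically preferred trans (3R) arrangement next to the fixed C4 (unactivated aryl methyl ethers should survive).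

Step 5
Reactants: 14 (3R,4R)-3,4-bis(3,4-dimethoxybenzyl)dihydrofuran-2(3H)-one
Product: 15 (2R,3R)-2,3-bis(3,4-dimethoxybenzyl)butane-1,4-diol
Conditions: LiAlH4 (1.5 equiv), THF, 0 °C to rt; H2O/aq NaOH work-up
Reagents that add atoms: none
Why: Hydride reduction of a lactone to the 1,4-diol with LiAlH4 is fast and touches neither stereocentre, and the trans lactone is already the stable C3 epimer.

Step 6
Reactants: 15 (2R,3R)-2,3-bis(3,4-dimethoxybenzyl)butane-1,4-diol
Product: 17 (3R,4R)-3,4-bis(3,4-dimethoxybenzyl)tetrahydrofuran (target), via monotosylate 16 (not isolated)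
Conditions: TsCl (1.1 equiv), pyridine, 0 °C to rt, then 60 °C
Reagents that add atoms: none
Why: Sulfonylation of one of the two symmetry-equivalent primary hydroxyls gives 16, whose remaining hydroxyl displaces tosylate in a 5-exo-tet intramolecular Williamson etherification, and since no bond to C3 or C4 is touched the (3R,4R) configuration is carried through.

Compound list
1 | diethyl malonate | CCOC(=O)CC(=O)OCC | starting material
2 | (R)-epichlorohydrin, (2R)-2-(chloromethyl)oxirane | ClC[C@H]1CO1 | starting material
3 | diethyl 2-[(2R)-3-chloro-2-hydroxypropyl]propanedioate (present as its sodium salt) | CCOC(=O)C(C[C@@H](O)CCl)C(=O)OCC | intermediate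
4 | diethyl 2-{[(2R)-oxiran-2-yl]methyl}propanedioate | CCOC(=O)C(C[C@@H]1CO1)C(=O)OCC | intermediate
5 | diethyl (2R)-2-(hydroxymethyl)cyclopropane-1,1-dicarboxylate (present as its sodium alkoxide) | CCOC(=O)C1(C[C@H]1CO)C(=O)OCC | intermediate
6 | ethyl (1S,5R)-2-oxo-3-oxabicyclo[3.1.0]hexane-1-carboxylate | CCOC(=O)[C@]12C[C@H]1COC2=O | intermediate
7 | 4-bromo-1,2-dimethoxybenzene | COc1ccc(Br)cc1OC | starting material
8 | (3,4-dimethoxyphenyl)magnesium bromide | COc1ccc([Mg]Br)cc1OC | intermediate
9 | 3,4-dimethoxybenzyl bromide | COc1ccc(CBr)cc1OC | starting material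
10 | bromomagnesium (4R)-4-(3,4-dimethoxybenzyl)-3-(ethoxycarbonyl)-4,5-dihydrofuran-2-olate | CCOC(=O)C1=C(O[Mg]Br)OC[C@@H]1Cc1ccc(OC)c(OC)c1 | intermediate
11 | ethyl (3R,4R)-3,4-bis(3,4-dimethoxybenzyl)-2-oxotetrahydrofuran-3-carboxylate (benzyl groups trans) | CCOC(=O)[C@]1(Cc2ccc(OC)c(OC)c2)C(=O)OC[C@@H]1Cc1ccc(OC)c(OC)c1 | intermediate
12 | lithium (4R)-3,4-bis(3,4-dimethoxybenzyl)-4,5-dihydrofuran-2-olate | [Li+].[O-]C1=C(Cc2ccc(OC)c(OC)c2)[C@@H](Cc2ccc(OC)c(OC)c2)CO1 | intermediate
13 | (3S,4R)-3,4-bis(3,4-dimethoxybenzyl)dihydrofuran-2(3H)-one (cis) | COc1ccc(C[C@@H]2C(=O)OC[C@@H]2Cc2ccc(OC)c(OC)c2)cc1OC | intermediate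
14 | (3R,4R)-3,4-bis(3,4-dimethoxybenzyl)dihydrofuran-2(3H)-one (trans) | COc1ccc(C[C@H]2C(=O)OC[C@@H]2Cc2ccc(OC)c(OC)c2)cc1OC | intermediate
15 | (2R,3R)-2,3-bis(3,4-dimethoxybenzyl)butane-1,4-diol | COc1ccc(C[C@@H](CO)[C@H](CO)Cc2ccc(OC)c(OC)c2)cc1OC | intermediate
16 | (2R,3R)-2,3-bis(3,4-dimethoxybenzyl)-4-hydroxybutyl 4-methylbenzenesulfonate | COc1ccc(C[C@@H](COS(=O)(=O)c3ccc(C)cc3)[C@H](CO)Cc2ccc(OC)c(OC)c2)cc1OC | intermediate
17 | (3R,4R)-3,4-bis(3,4-dimethoxybenzyl)tetrahydrofuran | COc1ccc(C[C@H]2COC[C@@H]2Cc2ccc(OC)c(OC)c2)cc1OC | target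

Total step count: 6. Longest linear sequence: 5 steps (steps 1, 3, 4, 5 and 6); step 2 is a one-step side branch.

Steps most likely to fail

Step 3. The capture of the enolate may be incomplete or misdirected: C-alkylation of the tightly chelated magnesium enolate may be slow, O-alkylation may compete, and residual arylmetal may consume the benzylic bromide. Fallback: the two bond formations are separated. Setting out from 6 and 8, the copper-catalysed opening is run as before, but enolate 10 is protonated with cold 1 M HCl, which should give ethyl (3S,4R)-4-(3,4-dimethoxybenzyl)-2-oxotetrahydrofuran-3-carboxylate F1 (C3 epimerisable). F1 is then benzylated as its potassium enolate (K2CO3, 9, acetone, reflux), which comes back to the route at 11.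

Step 4. Dealkylation of the hindered ethyl ester on the quaternary carbon may be sluggish, so that prolonged heating erodes material, and epimerisation to the trans isomer may stay incomplete. Fallback: the ester is removed by hydrolysis and thermal decarboxylation. Setting out from 11, saponification with KOH in aqueous ethanol at reflux should give dipotassium 2-(3,4-dimethoxybenzyl)-2-[(2R)-1-(3,4-dimethoxyphenyl)-3-hydroxypropan-2-yl]propanedioate F2. Acidification with HCl should re-close the lactone to (3R,4R)-3,4-bis(3,4-dimethoxybenzyl)-2-oxotetrahydrofuran-3-carboxylic acid F3 (either C3 epimer serves), which loses CO2 on heating in toluene at 110 °C. The DBU treatment of step 4 then comes back to the route at 14.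

Step 6. Sulfonylation of the second hydroxyl may outpace ring closure, or chloride may displace the sulfonate, so that conversion to the cyclic ether stalls. Fallback: the diol is bypassed and the lactone carbonyl is deoxygenated. Setting out from 14, partial reduction with iBu2AlH (CH2Cl2, −78 °C) should give (3R,4R)-3,4-bis(3,4-dimethoxybenzyl)tetrahydrofuran-2-ol F4 (anomer mixture). Ionic hydrogenation of this lactol with Et3SiH and BF3·OEt2 (CH2Cl2, −78 to 0 °C, silane present before the Lewis acid is added) comes back to the route at the target 17.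

Further compounds
F1 | step 3 | ethyl (3S,4R)-4-(3,4-dimethoxybenzyl)-2-oxotetrahydrofuran-3-carboxylate | CCOC(=O)[C@H]1C(=O)OC[C@@H]1Cc1ccc(OC)c(OC)c1
F2 | step 4 | dipotassium 2-(3,4-dimethoxybenzyl)-2-[(2R)-1-(3,4-dimethoxyphenyl)-3-hydroxypropan-2-yl]propanedioate | [K+].[K+].[O-]C(=O)C(Cc1ccc(OC)c(OC)c1)(C([O-])=O)[C@H](CO)Cc1ccc(OC)c(OC)c1
F3 | step 4 | (3R,4R)-3,4-bis(3,4-dimethoxybenzyl)-2-oxotetrahydrofuran-3-carboxylic acid | OC(=O)[C@]1(Cc2ccc(OC)c(OC)c2)C(=O)OC[C@@H]1Cc1ccc(OC)c(OC)c1
F4 | step 6 | (3R,4R)-3,4-bis(3,4-dimethoxybenzyl)tetrahydrofuran-2-ol | COc1ccc(C[C@H]2C(O)OC[C@@H]2Cc2ccc(OC)c(OC)c2)cc1OC
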